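**Plan**
- Retrosynthesis: the two phenols of ring A are masked as acetates. The C(=O)–C-alpha and C-beta–C6' bonds of the propanone chain are then cut together, giving a ring A aldehyde, ethylene and a ring B aryl bromide.
- Enabling feature: ring A is the 5,7-dihydroxychroman acylated at C6 and ring B is the chroman joined at C6'. The chain between them is a bare CH2–CH2 unit flanked by an aroyl carbon and an aryl carbon, which is ethylene inserted between an acyl and an aryl fragment.
- Forward, ring A: the pyran is built on 2,4,6-trihydroxybenzaldehyde by para-O-propargylation, acetylation, Claisen rearrangement/electrocyclisation and hydrogenation.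
- Forward, ring B and chain: the pyran is closed on 4-bromophenol by acid-mediated prenylation/cyclisation. The chain is then joined in one three-component operation and the acetates are removed.
- Stereochemistry: the target has no stereocentre and no stereogenic double bond, so nothing needs to be controlled.

Key step: step 6

Remark on the chemistry: the ring A phenols are carried as acetates. Of two methyl ethers flanking the ketone, only the one syn to the carbonyl oxygen can be cleaved with chelation assistance by a boron halide. Harsher Lewis acids could open the tertiary-alkyl aryl ether of ring A and re-close it onto the other phenol.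

Step 1
Reactants: 1 2,4,6-trihydroxybenzaldehyde; 2 3-chloro-3-methylbut-1-yne
Product: 3 2,6-dihydroxy-4-[(2-methylbut-3-yn-2-yl)oxy]benzaldehyde
Conditions: 2 (1.1 equiv), DBU (1.05 equiv), CuCl2·2H2O (1 mol%), MeCN, −5 to 0 °C
Reagents that add atoms: none
Why: Copper-catalysed propargylic substitution (phenoxide O-alkylation by a copper-activated tertiary propargyl chloride) should select the hydroxyl para to the formyl group, which is the most acidic and the first deprotonated by one equivalent of DBU, while the two ortho hydroxyls stay engaged with the formyl oxygen.

Step 2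
Reactants: 3 2,6-dihydroxy-4-[(2-methylbut-3-yn-2-yl)oxy]benzaldehyde
Product: 4 2-formyl-5-[(2-methylbut-3-yn-2-yl)oxy]-1,3-phenylene diacetate
Conditions: Ac2O (2.5 equiv), pyridine, DMAP (cat.), CH2Cl2, 0 °C to rt
Reagents that add atoms: acetic anhydride, CC(=O)OC(C)=O
Why: DMAP-catalysed O-acetylation caps both remaining phenols under non-acidic conditions that spare the aldehyde, the alkyne and the tertiary propargyl ether, and installs groups that have no hydridic C–H bond, tolerate nickel catalysis and later come off without acid.

Step 3
Reactants: 4 2-formyl-5-[(2-methylbut-3-yn-2-yl)oxy]-1,3-phenylene diacetate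
Product: 7 6-formyl-2,2-dimethyl-2H-chromene-5,7-diyl diacetate, via allenylphenol 5 (not isolated), via quinone methide 6 (not isolated)
Conditions: o-xylene, 140 °C
Reagents that add atoms: none
Why: Aromatic propargyl Claisen rearrangement and enolisation should give allenylphenol 5, a 1,5-hydrogen shift then gives quinone methide 6, and oxa-6π electrocyclisation closes the pyran; because the two other ring oxygens are acetylated, only the former ether oxygen can close, which fixes the formyl group at C6.

Step 4
Reactants: 7 6-formyl-2,2-dimethyl-2H-chromene-5,7-diyl diacetate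
Product: 8 6-formyl-2,2-dimethylchroman-5,7-diyl diacetate
Conditions: H2 (1 atm), Pd/C, Ph2S (cat.), EtOAc, rt
Reagents that add atoms: none
Why: Heterogeneous catalytic hydrogenation of the cis-disubstituted styrenic C3=C4 bond on Pd/C moderated with diphenyl sulfide should be far faster than reduction of the di-ortho-substituted aryl aldehyde and leaves the aryl acetates intact.

Step 5
Reactants: 9 4-bromophenol; 10 2-methylbut-3-en-2-ol
Product: 12 6-bromo-2,2-dimethylchroman, via prenylphenol 11 (not isolated)
Conditions: 9 (2 equiv), slow addition of 10, Amberlyst 15, 1,2-dichloroethane, 70 °C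
Reagents that add atoms: none
Why: Acid-catalysed Friedel–Crafts prenylation by the dimethylallyl cation ortho to the hydroxyl (the para position carries bromine) gives prenylphenol 11, which closes to the chroman by Markovnikov hydroalkoxylation of the trisubstituted alkene under the same acid.

Step 6
Reactants: 8 6-formyl-2,2-dimethylchroman-5,7-diyl diacetate; 13 ethylene; 12 6-bromo-2,2-dimethylchroman
Product: 14 6-[3-(2,2-dimethylchroman-6-yl)propanoyl]-2,2-dimethylchroman-5,7-diyl diacetate
Conditions: 8 (1.5 equiv), 12 (1.0 equiv), ethylene (4 bar), (n-Bu4N)4[W10O32] (4 mol%), NiBr2(dme) (10 mol%), 4,4'-di-tert-butyl-2,2'-bipyridine (12 mol%), Na2CO3 (2 equiv), MeCN, 390 nm LEDs, 25 °C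
Reagents that add atoms: none
Why: Proposed new method: photoexcited decatungstate should abstract the hydridic formyl hydrogen of 8 to give a σ-aroyl radical that adds to ethylene (carbonyl carbon–C-alpha bond), and the resulting primary 3-aryl-3-oxopropyl radical should be trapped by the aryl–nickel bromide formed from 12 and zerovalent nickel, after which reductive elimination from trivalent nickel forms C-beta–C6' and the reduced polyoxometalate returns nickel to its low-valent state. The closest known reaction types are decatungstate/nickel acyl C–H arylation of aldehydes, decatungstate/nickel three-component acyl- or alkyl-arylation of activated alkenes, and nickel/photoredox dicarbofunctionalisation of ethylene with alkyl radicals; the untested element is an aroyl radical combined with unactivated ethylene. No ring closes and no stereocentre is formed. The selectivity needed is three-component coupling over direct aroyl–aryl coupling, over simple hydroacylation and over double ethylene insertion: the two ortho acetoxy groups should shield the aroyl radical from nickel so that ethylene intercepts it first, whereas the unhindered primary radical should be captured by nickel faster than it adds a second ethylene at moderate pressure. Because ethylene is symmetric, the alternative order (aryl–nickel insertion into ethylene, then aroyl-radical capture) converges on the same product, so no regiochemical question arises. Acetates, unlike ethers with α-oxy C–H bonds, keep hydrogen abstraction directed at the formyl group, and the mild insoluble carbonate base should not cleave them.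

Step 7
Reactants: 14 6-[3-(2,2-dimethylchroman-6-yl)propanoyl]-2,2-dimethylchroman-5,7-diyl diacetate
Product: 15 1-(5,7-dihydroxy-2,2-dimethylchroman-6-yl)-3-(2,2-dimethylchroman-6-yl)propan-1-one
Conditions: K2CO3 (0.3 equiv), MeOH, 0 °C to rt; aq. NH4Cl
Reagents that add atoms: none
Why: Base-catalysed transesterification of the two aryl acetates (Zemplén-type methanolysis) releases the hydrogen-bonded 2,6-dihydroxyaryl ketone without any Lewis or Brønsted acid, so neither tertiary-alkyl aryl ether can open or transpose and the enolisable ketone is not engaged.

**Compound list**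
1 | 2,4,6-trihydroxybenzaldehyde | O=Cc1c(O)cc(O)cc1O | starting material
2 | 3-chloro-3-methylbut-1-yne | CC(C)(Cl)C#C | starting material
3 | 2,6-dihydroxy-4-[(2-methylbut-3-yn-2-yl)oxy]benzaldehyde | O=Cc1c(O)cc(OC(C)(C)C#C)cc1O | intermediate
4 | 2-formyl-5-[(2-methylbut-3-yn-2-yl)oxy]-1,3-phenylene diacetate | O=Cc1c(OC(C)=O)cc(OC(C)(C)C#C)cc1OC(C)=O | intermediate
5 | allenylphenol, 2-formyl-5-hydroxy-4-(3-methylbuta-1,2-dien-1-yl)-1,3-phenylene diacetate (step 3, not isolated) | O=Cc1c(OC(C)=O)cc(O)c(C=C=C(C)C)c1OC(C)=O | intermediate
6 | quinone methide, 2-formyl-4-[(Z)-3-methylbut-2-en-1-ylidene]-5-oxocyclohexa-2,6-diene-1,3-diyl diacetate (step 3, not isolated) | O=CC1=C(OC(C)=O)/C(=C/C=C(C)C)C(=O)C=C1OC(C)=O | intermediate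
7 | 6-formyl-2,2-dimethyl-2H-chromene-5,7-diyl diacetate | CC1(C)C=Cc2c(OC(C)=O)c(C=O)c(OC(C)=O)cc2O1 | intermediate
8 | 6-formyl-2,2-dimethylchroman-5,7-diyl diacetate (ring A aldehyde) | CC1(C)CCc2c(OC(C)=O)c(C=O)c(OC(C)=O)cc2O1 | intermediate
9 | 4-bromophenol | Oc1ccc(Br)cc1 | starting material
10 | 2-methylbut-3-en-2-ol | CC(C)(O)C=C | starting material
11 | prenylphenol, 4-bromo-2-(3-methylbut-2-en-1-yl)phenol (step 5, not isolated) | CC(C)=CCc1cc(Br)ccc1O | intermediate
12 | 6-bromo-2,2-dimethylchroman (ring B bromide) | CC1(C)CCc2cc(Br)ccc2O1 | intermediate
13 | ethylene | C=C | starting material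
14 | 6-[3-(2,2-dimethylchroman-6-yl)propanoyl]-2,2-dimethylchroman-5,7-diyl diacetate | CC1(C)CCc2cc(CCC(=O)c3c(OC(C)=O)cc4c(c3OC(C)=O)CCC(C)(C)O4)ccc2O1 | intermediate
15 | 1-(5,7-dihydroxy-2,2-dimethylchroman-6-yl)-3-(2,2-dimethylchroman-6-yl)propan-1-one | CC1(C)CCc2cc(CCC(=O)c3c(O)cc4c(c3O)CCC(C)(C)O4)ccc2O1 | target

**Step count**
Total steps: 7. Longest linear sequence: 6 steps (steps 1, 2, 3, 4, 6, 7); step 5 is the convergent branch.

**Steps most likely to fail**

Step 6 (proposed new method). Several processes could divert the reaction:
- nickel may capture the aroyl radical before it meets ethylene, leading to direct aroyl–aryl coupling;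
- the primary radical may add further ethylene or be quenched by back hydrogen transfer;
- decatungstate may abstract at the benzylic C4–H positions.

Fallback with known chemistry, setting out from 12 and returning at 14: bromine–lithium exchange of 12 (n-BuLi, THF, −78 °C) gives (2,2-dimethylchroman-6-yl)lithium F1. This opens ethylene oxide to give, after aqueous work-up, 2-(2,2-dimethylchroman-6-yl)ethan-1-ol F2. An Appel reaction (CBr4, PPh3, CH2Cl2, 0 °C) converts it into 6-(2-bromoethyl)-2,2-dimethylchroman F3. F3 is then joined to aldehyde 8 by the established nickel/photoredox/hydrogen-atom-transfer aldehyde C–H alkylation with alkyl bromides (Ir[dF(CF3)ppy]2(dtbbpy)PF6, NiBr2(dme), 4,4'-di-tert-butyl-2,2'-bipyridine, quinuclidine, K2CO3, 1,4-dioxane, blue LEDs), giving 14. The two carbons of the chain then come from ethylene oxide, and no radical addition to an alkene is needed.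

Step 1. Alkylation may not stop at the para oxygen: a second etherification or C-propargylation of the electron-rich ring would erode site selectivity. Fallback, setting out from 1 and returning at 7: condensation of 1 with 3-methylbut-2-enal under ethylenediammonium diacetate catalysis (toluene, 110 °C) proceeds by Knoevenagel-type condensation and oxa-6π electrocyclisation. It should close onto the non-chelated para hydroxyl and give 5,7-dihydroxy-2,2-dimethyl-2H-chromene-6-carbaldehyde F4. Acetylation (Ac2O, pyridine, DMAP) then gives 7, bypassing steps 1 to 3.

Step 5. Oligomerisation of the allyl cation may outrun Friedel–Crafts attack on the bromine-deactivated phenol, and a second prenylation at C8 may follow. Fallback, setting out from 9 and returning at 12: Friedel–Crafts acylation/oxa-Michael annulation of 9 with 3-methylbut-2-enoic acid in P2O5/MeSO3H (70 °C) gives 6-bromo-2,2-dimethylchroman-4-one F5. Ionic hydrogenation (Et3SiH, CF3CO2H, 60 °C) then removes the benzylic carbonyl to give 12.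

**Further compounds**
F1 | step 6 | (2,2-dimethylchroman-6-yl)lithium | [Li]c1ccc2OC(C)(C)CCc2c1
F2 | step 6 | 2-(2,2-dimethylchroman-6-yl)ethan-1-ol | OCCc1ccc2OC(C)(C)CCc2c1
F3 | step 6 | 6-(2-bromoethyl)-2,2-dimethylchroman | BrCCc1ccc2OC(C)(C)CCc2c1
F4 | step 1 | 5,7-dihydroxy-2,2-dimethyl-2H-chromene-6-carbaldehyde | CC1(C)C=Cc2c(O)c(C=O)c(O)cc2O1
F5 | step 5 | 6-bromo-2,2-dimethylchroman-4-one | CC1(C)CC(=O)c2cc(Br)ccc2O1
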